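**Retrosynthetic overview**

1. The target comes from a bis-silyl ester by fluoride desilylation, which comes from aroylation at O2 of a primary-TBS glycerol ether with 4-(TBS-oxy)benzoyl chloride, which in turn comes from acetonide hydrolysis and primary silylation of the triene ether of (R)-solketal.
2. Feature carrying the strategy: in the C4=C5–C6=C7–C8=C9 triene of the dodecatrienyl chain the Z bond (C6=C7) sits in the middle, flanked by the E-alkenyl carbons C5 and C8. C6=C7 is therefore a two-carbon linchpin with bromine at C7 and MIDA-masked boron at C6.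
3. Key disconnections are C7–C8 and C5–C6. (E)-Pent-1-enylboronic acid (C8–C12), (Z)-2-bromovinyl MIDA boronate (C6–C7) and the (E)-5-iodopent-4-enyl ether of (R)-solketal (C1–C5 plus glycerol) are joined in one flask.
4. The iodide comes from (R)-solketal and pent-4-ynyl tosylate, then hydrozirconation and iodination. The linchpin comes from ethynyl MIDA boronate by bromination and diimide reduction.
5. No ring is formed: the benzene ring is bought with 4-hydroxybenzoic acid and the dioxolane of solketal is only a protecting group. The one stereocentre (glycerol C2) is bought with (R)-solketal.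

Key step: step 6

Remark on configuration: no bond to the glycerol carbon is broken anywhere. Its descriptor changes (R in 3, 4, 5, 12; S in 13; R in 14, 18; S in 19) only because the CIP ranking of its substituents changes.

Remark on handling: all triene-containing compounds (12 onwards) are to be kept under argon, shielded from light and below about 45 °C.

**Route**

Step 1
Reactants: 1 pent-4-yn-1-ol
Product: 2 pent-4-yn-1-yl 4-methylbenzenesulfonate
Conditions: TsCl, Et3N, DMAP (cat.), CH2Cl2, 0 °C → rt
Reagents that add atoms: 4-toluenesulfonyl chloride, Cc1ccc(cc1)S(Cl)(=O)=O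
Why: O-Sulfonylation of an unhindered primary alcohol under amine base with DMAP catalysis is routine, and the terminal alkyne is inert to it.

Step 2
Reactants: 3 (R)-solketal, (R)-(2,2-dimethyl-1,3-dioxolan-4-yl)methanol; 2 pent-4-yn-1-yl 4-methylbenzenesulfonate
Product: 4 (R)-2,2-dimethyl-4-[(pent-4-yn-1-yloxy)methyl]-1,3-dioxolane
Conditions: 3, NaH, THF/DMF, 0 °C; then 2, Bu4NI (cat.), rt → 40 °C
Reagents that add atoms: none
Why: Williamson ether synthesis, in which the sodium alkoxide of 3 (made with slightly less than one equivalent of NaH so that no base is left for the alkyne C–H) displaces the primary tosylate by SN2, while the base-stable acetonide and the stereocentre take no part.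

Step 3
Reactants: 4 (R)-2,2-dimethyl-4-[(pent-4-yn-1-yloxy)methyl]-1,3-dioxolane
Product: 5 (R)-4-{[(E)-5-iodopent-4-en-1-yloxy]methyl}-2,2-dimethyl-1,3-dioxolane
Conditions: Cp2Zr(H)Cl, THF, rt, dark; then I2, THF, 0 °C; Na2S2O3/NaHCO3 work-up
Reagents that add atoms: iodine, II
Why: Hydrozirconation–iodination, in which Cp2Zr(H)Cl adds Zr–H syn across the terminal alkyne with zirconium on the terminal carbon and iodine cleaves the C–Zr bond with retention, so the E-1-iodoalkene should form as one regio- and stereoisomer with the ether and acetal oxygens tolerated.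

Step 4
Reactants: 6 ethynylboronic acid MIDA ester (MIDA = N-methyliminodiacetic acid)
Product: 7 (bromoethynyl)boronic acid MIDA ester
Conditions: NBS, AgNO3 (cat.), acetone, rt, dark
Reagents that add atoms: N-bromosuccinimide, BrN1C(=O)CCC1=O
Why: Silver-catalysed electrophilic bromination of a terminal alkyne through the silver acetylide is a standard route to 1-bromoalkynes, and the tetracoordinate MIDA boronate is inert to NBS and AgNO3.

Step 5
Reactants: 7 (bromoethynyl)boronic acid MIDA ester
Product: 8 (Z)-(2-bromovinyl)boronic acid MIDA ester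
Conditions: KO2CN=NCO2K, AcOH (slow addition), MeCN, rt
Reagents that add atoms: none
Why: Diimide reduction, in which diazene released from the azodicarboxylate by protonation and decarboxylation passes two hydrogens to one face of the alkyne through a concerted six-centre transition state and so gives the Z-alkene, with no metal present to cleave C–Br or C–B and with the reagent charge limited to hold back the slower reduction of the alkene.

Step 6
Reactants: 9 (E)-pent-1-enylboronic acid; 8 (Z)-(2-bromovinyl)boronic acid MIDA ester; 5 (R)-4-{[(E)-5-iodopent-4-en-1-yloxy]methyl}-2,2-dimethyl-1,3-dioxolane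
Product: 12 (R)-4-{[(4E,6Z,8E)-dodeca-4,6,8-trien-1-yloxy]methyl}-2,2-dimethyl-1,3-dioxolane, via (1Z,3E)-hepta-1,3-dienylboronic acid MIDA ester 10 (not isolated), via (1Z,3E)-hepta-1,3-dienylboronic acid 11 (not isolated)
Conditions: 9 (slight excess), 8, Pd(OAc)2 (cat.), 2-dicyclohexylphosphino-2',6'-dimethoxybiphenyl (SPhos), anhydrous KF, toluene, rt, dark, until 8 is consumed; then 5 (limiting), THF, degassed aq. K3PO4 (3 M), rt → 45 °C
Reagents that add atoms: none
Why: Zerovalent palladium formed from Pd(OAc)2 and SPhos inserts into the C–Br bond of 8 with retention, boronic acid 9 transmetalates as its fluoride-activated ate complex and reductive elimination makes C7–C8 (10), while the pyramidal, N→B-bound MIDA boron has no empty p orbital and stays out of transmetalation under anhydrous fluoride. Iodide 5 and aqueous K3PO4 are then added; the MIDA cage hydrolyses slowly and the free dienylboronic acid 11 is trapped as it forms by the alkenylpalladium iodide from 5, making C5–C6. The closest known reaction type is the iterative Suzuki–Miyaura coupling of halovinyl MIDA boronates with slow in situ release of the boronic acid. No ring is closed and no stereocentre is created; the glycerol stereocentre of 5 is a spectator. The step needs chemoselectivity between the two boron centres, secured by the MIDA mask, and retention of E, Z and E geometry, secured because oxidative addition, transmetalation and reductive elimination at sp2 carbon are all stereoretentive and the fast SPhos-ligated catalyst consumes the Z-dienylboronic acid before it can isomerise or protodeboronate. Bromide 8 is used up before 5 enters, so only the iodide acts as electrophile in the second stage, and the base-stable acetonide is the only protecting group present.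

Step 7
Reactants: 12 (R)-4-{[(4E,6Z,8E)-dodeca-4,6,8-trien-1-yloxy]methyl}-2,2-dimethyl-1,3-dioxolane
Product: 13 (S)-3-[(4E,6Z,8E)-dodeca-4,6,8-trien-1-yloxy]propane-1,2-diol
Conditions: AcOH/H2O/THF (4:1:1), rt → 35 °C, dark
Reagents that add atoms: none
Why: Acid-catalysed acetal hydrolysis of a terminal acetonide proceeds in weak acid, which should not protonate a triene that has no allylic leaving group, and no C–O bond at the stereocentre is broken.

Step 8
Reactants: 13 (S)-3-[(4E,6Z,8E)-dodeca-4,6,8-trien-1-yloxy]propane-1,2-diol
Product: 14 (R)-1-[(tert-butyldimethylsilyl)oxy]-3-[(4E,6Z,8E)-dodeca-4,6,8-trien-1-yloxy]propan-2-ol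
Conditions: TBSCl (1.05 equiv), imidazole, CH2Cl2, −10 → 0 °C
Reagents that add atoms: tert-butyldimethylsilyl chloride, CC(C)(C)[Si](C)(C)Cl
Why: Silyl ether formation with a bulky chlorosilane is kinetically selective for the primary over the secondary hydroxyl of a 1,2-diol, so the secondary OH should stay free for the ester.

Step 9
Reactants: 15 4-hydroxybenzoic acid
Product: 16 tert-butyldimethylsilyl 4-[(tert-butyldimethylsilyl)oxy]benzoate
Conditions: TBSCl (2.3 equiv), imidazole, DMF, rt; hexane extraction, cold NaHCO3 wash
Reagents that add atoms: tert-butyldimethylsilyl chloride, CC(C)(C)[Si](C)(C)Cl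
Why: Silylation with TBSCl and imidazole caps both the phenol and the carboxylic acid, and the silyl ester so formed is the direct precursor of the acid chloride.

Step 10
Reactants: 16 tert-butyldimethylsilyl 4-[(tert-butyldimethylsilyl)oxy]benzoate
Product: 17 4-[(tert-butyldimethylsilyl)oxy]benzoyl chloride
Conditions: (COCl)2, DMF (cat.), CH2Cl2, 0 °C → rt; evaporate, use crude
Reagents that add atoms: oxalyl chloride, ClC(=O)C(=O)Cl
Why: Conversion of a silyl ester into an acid chloride by the chloroiminium salt from DMF and oxalyl chloride (Vilsmeier-type activation) releases TBSCl instead of HCl, so the aryl silyl ether should survive under essentially neutral conditions.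

Step 11
Reactants: 14 (R)-1-[(tert-butyldimethylsilyl)oxy]-3-[(4E,6Z,8E)-dodeca-4,6,8-trien-1-yloxy]propan-2-ol; 17 4-[(tert-butyldimethylsilyl)oxy]benzoyl chloride
Product: 18 (R)-1-[(tert-butyldimethylsilyl)oxy]-3-[(4E,6Z,8E)-dodeca-4,6,8-trien-1-yloxy]propan-2-yl 4-[(tert-butyldimethylsilyl)oxy]benzoate
Conditions: pyridine, DMAP (cat.), CH2Cl2, 0 °C → rt, dark
Reagents that add atoms: none
Why: DMAP-catalysed acylation of the secondary alcohol through the N-acylpyridinium ion; the primary silyl ether fixes the ester at O2, only the O–H bond reacts so the stereocentre is untouched, and the triene is inert.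

Step 12
Reactants: 18 (R)-1-[(tert-butyldimethylsilyl)oxy]-3-[(4E,6Z,8E)-dodeca-4,6,8-trien-1-yloxy]propan-2-yl 4-[(tert-butyldimethylsilyl)oxy]benzoate
Product: 19 (S)-1-[(4E,6Z,8E)-dodeca-4,6,8-trien-1-yloxy]-3-hydroxypropan-2-yl 4-hydroxybenzoate
Conditions: Bu4NF/AcOH (1:1, excess), THF, 0 °C → rt, dark
Reagents that add atoms: none
Why: Fluoride-mediated desilylation, driven by the strong Si–F bond, removes the aryl and the primary alkyl TBS groups, and the acetic acid buffer keeps the freed primary hydroxyl and phenol protonated, which should hold back acyl migration from O2 to O3 through the alkoxide and cleavage of the benzoate.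

**Compound list**

1 | pent-4-yn-1-ol | OCCCC#C | starting material
2 | pent-4-yn-1-yl 4-methylbenzenesulfonate | C#CCCCOS(=O)(=O)c1ccc(C)cc1 | intermediate
3 | (R)-solketal, (R)-(2,2-dimethyl-1,3-dioxolan-4-yl)methanol | OC[C@H](CO1)OC1(C)C | starting material
4 | (R)-2,2-dimethyl-4-[(pent-4-yn-1-yloxy)methyl]-1,3-dioxolane | C#CCCCOC[C@H](CO1)OC1(C)C | intermediate
5 | (R)-4-{[(E)-5-iodopent-4-en-1-yloxy]methyl}-2,2-dimethyl-1,3-dioxolane | I/C=C/CCCOC[C@H](CO1)OC1(C)C | intermediate
6 | ethynylboronic acid MIDA ester | C[N+]12CC(=O)O[B-]1(OC(=O)C2)C#C | starting material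
7 | (bromoethynyl)boronic acid MIDA ester | C[N+]12CC(=O)O[B-]1(OC(=O)C2)C#CBr | intermediate
8 | (Z)-(2-bromovinyl)boronic acid MIDA ester | C[N+]12CC(=O)O[B-]1(OC(=O)C2)/C=C\Br | intermediate
9 | (E)-pent-1-enylboronic acid | CCC/C=C/B(O)O | starting material
10 | (1Z,3E)-hepta-1,3-dienylboronic acid MIDA ester | C[N+]12CC(=O)O[B-]1(OC(=O)C2)/C=C\C=C\CCC | intermediate (not isolated)
11 | (1Z,3E)-hepta-1,3-dienylboronic acid | CCC/C=C/C=C\B(O)O | intermediate (not isolated)
12 | (R)-4-{[(4E,6Z,8E)-dodeca-4,6,8-trien-1-yloxy]methyl}-2,2-dimethyl-1,3-dioxolane | CCC/C=C/C=C\C=C\CCCOC[C@H](CO1)OC1(C)C | intermediate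
13 | (S)-3-[(4E,6Z,8E)-dodeca-4,6,8-trien-1-yloxy]propane-1,2-diol | CCC/C=C/C=C\C=C\CCCOC[C@H](CO)O | intermediate
14 | (R)-1-[(tert-butyldimethylsilyl)oxy]-3-[(4E,6Z,8E)-dodeca-4,6,8-trien-1-yloxy]propan-2-ol | CCC/C=C/C=C\C=C\CCCOC[C@H](CO[Si](C)(C)C(C)(C)C)O | intermediate
15 | 4-hydroxybenzoic acid | OC(=O)c1ccc(O)cc1 | starting material
16 | tert-butyldimethylsilyl 4-[(tert-butyldimethylsilyl)oxy]benzoate | CC(C)(C)[Si](C)(C)OC(=O)c1ccc(O[Si](C)(C)C(C)(C)C)cc1 | intermediate
17 | 4-[(tert-butyldimethylsilyl)oxy]benzoyl chloride | ClC(=O)c1ccc(O[Si](C)(C)C(C)(C)C)cc1 | intermediate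
18 | (R)-1-[(tert-butyldimethylsilyl)oxy]-3-[(4E,6Z,8E)-dodeca-4,6,8-trien-1-yloxy]propan-2-yl 4-[(tert-butyldimethylsilyl)oxy]benzoate | CCC/C=C/C=C\C=C\CCCOC[C@H](CO[Si](C)(C)C(C)(C)C)OC(=O)c1ccc(O[Si](C)(C)C(C)(C)C)cc1 | intermediate
19 | (S)-1-[(4E,6Z,8E)-dodeca-4,6,8-trien-1-yloxy]-3-hydroxypropan-2-yl 4-hydroxybenzoate | CCC/C=C/C=C\C=C\CCCOC[C@H](CO)OC(=O)c1ccc(O)cc1 | target

**Step count and risks**

Total step count: 12. Longest linear sequence: 8 steps (steps 1, 2, 3, 6, 7, 8, 11, 12).

Steps most likely to fail:

Step 6. The released Z-dienylboronic acid may protodeboronate or lose its Z geometry at C6=C7 before it couples. Leftover pentenylboronic acid may also couple directly with the iodide, and homocoupling may compete. The fallback sets out from compound 4 and comes back to the route at compound 12. It takes the Z geometry from a Wittig reaction instead of from the linchpin. Commercial (E)-hex-2-enal (CCC/C=C/C=O) is converted by Stork–Zhao olefination ([Ph3PCH2I]I, NaN(SiMe3)2, THF/DMPU, −78 °C) into (1Z,3E)-1-iodohepta-1,3-diene F1. Alkyne 4 is hydroborated with pinacolborane under Cp2Zr(H)Cl catalysis (Et3N, rt → 40 °C) to give the E-alkenyl pinacol boronate (R)-4-({[(E)-5-(4,4,5,5-tetramethyl-1,3,2-dioxaborolan-2-yl)pent-4-en-1-yl]oxy}methyl)-2,2-dimethyl-1,3-dioxolane F2. A stereoretentive Suzuki coupling of F1 with F2 (Pd(PPh3)4, aq. KOH, THF, rt, dark) forms the same C5–C6 bond and should give 12.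

Step 12. The aroyl group may migrate from O2 to O3 once the primary hydroxyl is set free, or the primary silyl ether may be cleaved too slowly under buffered fluoride so that forcing is needed. The fallback sets out from compound 18 and comes back at compound 19. It removes the two silyl groups in two stages so that the primary hydroxyl is only released under acidic conditions. KHF2 in MeOH at rt should cleave the aryl silyl ether alone and give (R)-1-[(tert-butyldimethylsilyl)oxy]-3-[(4E,6Z,8E)-dodeca-4,6,8-trien-1-yloxy]propan-2-yl 4-hydroxybenzoate F3. HF·pyridine buffered with pyridine in THF at 0 °C then removes the primary silyl ether without an alkoxide ever being formed, giving 19.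

Step 7. Acid may isomerise the C6=C7 Z bond or add to the triene if the acetal hydrolysis is slow and has to be forced. The fallback sets out from compound 5 and comes back at compound 14. It moves the acid step to before the triene exists. AcOH/H2O/THF on iodide 5 should give (S)-3-[(E)-5-iodopent-4-en-1-yloxy]propane-1,2-diol F4. TBSCl and imidazole at −10 °C then give (R)-1-[(tert-butyldimethylsilyl)oxy]-3-[(E)-5-iodopent-4-en-1-yloxy]propan-2-ol F5. F5 takes the place of 5 in the second stage of step 6 (same catalyst, aq. K3PO4, THF). The primary silyl ether and the free secondary hydroxyl tolerate these conditions, and the coupling should deliver 14 directly.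

**Further compounds**

F1 | step 6 | (1Z,3E)-1-iodohepta-1,3-diene | CCC/C=C/C=C\I
F2 | step 6 | (R)-4-({[(E)-5-(4,4,5,5-tetramethyl-1,3,2-dioxaborolan-2-yl)pent-4-en-1-yl]oxy}methyl)-2,2-dimethyl-1,3-dioxolane | CC1(C)OB(/C=C/CCCOC[C@H](CO2)OC2(C)C)OC1(C)C
F3 | step 12 | (R)-1-[(tert-butyldimethylsilyl)oxy]-3-[(4E,6Z,8E)-dodeca-4,6,8-trien-1-yloxy]propan-2-yl 4-hydroxybenzoate | CCC/C=C/C=C\C=C\CCCOC[C@H](CO[Si](C)(C)C(C)(C)C)OC(=O)c1ccc(O)cc1
F4 | step 7 | (S)-3-[(E)-5-iodopent-4-en-1-yloxy]propane-1,2-diol | I/C=C/CCCOC[C@H](CO)O
F5 | step 7 | (R)-1-[(tert-butyldimethylsilyl)oxy]-3-[(E)-5-iodopent-4-en-1-yloxy]propan-2-ol | I/C=C/CCCOC[C@H](CO[Si](C)(C)C(C)(C)C)O
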